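**Plan**

- Feature: in each half the benzenoid ring C5–C8 is oxygenated at C5, C7 and C8 and keeps one hydrogen, at C6. A benzannulation that joins a methoxycarbene carbon (C5), the two carbons of a terminal ynol ether (C6–H, C7–O) and a carbonyl ligand (C8–O) to an existing benzene ring gives exactly this ring.
- Cuts: the six aryl ethers first; then the bond between the ether oxygen and the quinone carbon C2, which leaves a 2-bromoquinone and a tertiary alcohol that both come from one 2-hydroxy-1,4-naphthoquinone; then, in the naphthol behind it, C5–C6, C7–C8 and C8–C8a.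
- Forward: the ethyl-bearing ring is present from the start (benzene-1,2,4-triol as its tris-methoxymethyl ether, ethylated by directed lithiation, brominated, turned into the chromium carbene complex). The benzannulation closes the C5–C8 ring. Acid and air then convert only the first ring into the hydroxyquinone, the two partners are made from it and joined through oxygen, and the ethers are removed.
- Stereochemistry: the single stereocentre, C3' of the trione half, is set as S by a catalyst-controlled α-hydroxylation of the hydroxyquinone. It is not touched afterwards, because the ether is closed at the quinone carbon and C3' bears no hydrogen.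

Key step: step 5

Remark: naphthalene locants follow one half of the target (C1 and C4 the carbonyl carbons of the ethyl-bearing ring, C2 oxygen, C3 ethyl, C5–C8 the second ring; primes for the trione half).
Remark: the sense of induction in step 9 cannot be predicted safely for this substrate; it is assumed that one antipode of the ligand (both are accessible from (S)- and (R)-pipecolic acid) delivers the S alcohol and that this antipode is used.

**Route**

Step 1
Reactants: 1 benzene-1,2,4-triol
Product: 2 1,2,4-tris(methoxymethoxy)benzene
Conditions: MOMCl (3.6 equiv), K2CO3 (4 equiv), acetone, 0 °C → rt, argon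
Reagents that add atoms: chloromethyl methyl ether, COCCl
Why: Williamson-type O-alkylation of the three phenols by the reactive α-chloro ether installs acid-labile acetals that also act as strong ortho-directing groups in the next step.

Step 2
Reactants: 2 1,2,4-tris(methoxymethoxy)benzene; 3 iodoethane
Product: 5 2-ethyl-1,3,4-tris(methoxymethoxy)benzene, via aryllithium 4 (not isolated)
Conditions: n-BuLi (1.1 equiv), THF, 0 °C, 1 h; then iodoethane (1.5 equiv), 0 °C → rt
Reagents that add atoms: iodoethane (compound 3), CCI
Why: Directed ortho-metalation removes the hydrogen flanked by two acetal oxygens, the most acidic one through cooperative coordination of lithium as in 1,2,4-trialkoxybenzenes, and the aryllithium is alkylated by iodoethane in an SN2 reaction.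

Step 3
Reactants: 5 2-ethyl-1,3,4-tris(methoxymethoxy)benzene
Product: 6 1-bromo-3-ethyl-2,4,5-tris(methoxymethoxy)benzene
Conditions: NBS (1.05 equiv), MeCN, 0 °C → rt, dark
Reagents that add atoms: N-bromosuccinimide, O=C1CCC(=O)N1Br
Why: Electrophilic aromatic bromination of a 2,3,6-trialkoxy-alkylbenzene is expected at the carbon ortho to the isolated alkoxy group and para to the central one, the doubly activated site, and not at the carbon para to ethyl.

Step 4
Reactants: 6 1-bromo-3-ethyl-2,4,5-tris(methoxymethoxy)benzene; 7 hexacarbonylchromium Cr(CO)6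
Product: 10 pentacarbonyl{[3-ethyl-2,4,5-tris(methoxymethoxy)phenyl](methoxy)methylidene}chromium, via aryllithium 8 (not isolated), via lithium acylchromate 9 (not isolated)
Conditions: n-BuLi (1.05 equiv), Et2O, −78 °C; Cr(CO)6 (1.1 equiv), Et2O, 0 °C → rt; solvent exchange; MeOTf (1.3 equiv), CH2Cl2, 0 °C
Reagents that add atoms: hexacarbonylchromium Cr(CO)6 (compound 7), O=C=[Cr](=C=O)(=C=O)(=C=O)(=C=O)=C=O; methyl trifluoromethanesulfonate, COS(=O)(=O)C(F)(F)F
Why: Fischer carbene synthesis, in which bromine–lithium exchange, addition of the aryllithium to a carbonyl ligand and O-methylation of the hard acylate oxygen follow one another, the last being much faster than attack of the methylating agent on the acetal oxygens.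

Step 5
Reactants: 10 pentacarbonyl{[3-ethyl-2,4,5-tris(methoxymethoxy)phenyl](methoxy)methylidene}chromium; 11 ethoxyacetylene
Product: 13 7-ethoxy-3-ethyl-5-methoxy-1,2,4-tris(methoxymethoxy)naphthalen-8-ol, via tricarbonylchromium naphthol complex 12 (not isolated)
Conditions: ethoxyacetylene (3 equiv, ca. 40 wt % in hexanes), THF, 50 °C, sealed tube, argon, 16 h; then air, Et2O, rt, 30 min; rapid SiO2 filtration under argon
Reagents that add atoms: ethoxyacetylene (compound 11), CCOC#C
Why: Thermal loss of one CO from 10 opens a site on chromium, the alkyne inserts into the Cr=C bond with its unsubstituted carbon bonding to the carbene carbon (C5–C6), a carbonyl ligand inserts to give a chromium-bound dienylketene (C7–C8), and this closes onto the free ortho carbon of the aryl group (C8–C8a) and tautomerises to the 4-methoxy-1-naphthol, first held as its Cr(CO)3 complex 12. The closest known reaction type is the Dötz benzannulation of aryl(alkoxy)carbene pentacarbonylchromium complexes with terminal alkynes. The one ring formed, C4a–C5–C6–C7–C8–C8a, closes by 6π-electrocyclisation of the dienylketene followed by enolisation. No stereocentre is created. The step needs one orientation of the alkyne, and both the steric rule for terminal alkynes (substituted carbon next to the CO-derived carbon) and the polarisation of the ynol ether (nucleophilic CH carbon to the electrophilic carbene carbon) place OEt at C7 beside the C8 hydroxyl. It also needs ring closure at one ortho carbon only, which is assured because the other ortho carbon carries a methoxymethoxy group, while an alkoxycarbene in THF favours CO insertion and phenol formation over indene or furan products.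

Step 6
Reactants: 13 7-ethoxy-3-ethyl-5-methoxy-1,2,4-tris(methoxymethoxy)naphthalen-8-ol
Product: 14 7-ethoxy-3-ethyl-5,8-dimethoxy-1,2,4-tris(methoxymethoxy)naphthalene
Conditions: MeI (3 equiv), Cs2CO3 (2 equiv), DMF, rt, argon
Reagents that add atoms: iodomethane, CI
Why: Williamson O-methylation of the hindered, oxidation-prone naphthol caps C8–O, so that the C5–C8 ring can no longer become a quinone.

Step 7
Reactants: 14 7-ethoxy-3-ethyl-5,8-dimethoxy-1,2,4-tris(methoxymethoxy)naphthalene
Product: 16 7-ethoxy-3-ethyl-2-hydroxy-5,8-dimethoxynaphthalene-1,4-dione, via naphthalenetriol 15 (not isolated)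
Conditions: 6 M HCl (aq)/THF 1:4, 45 °C, argon; then air, rt
Reagents that add atoms: none
Why: Acid hydrolysis of the three acetals frees the 1,2,4-triol of the ethyl-bearing ring only, and a 1,2,4-trihydroxynaphthalene is autoxidised by air to the 2-hydroxy-1,4-naphthoquinone, which fixes the quinone in the ring that carries ethyl while C5, C7 and C8 remain ethers.

Step 8
Reactants: 16 7-ethoxy-3-ethyl-2-hydroxy-5,8-dimethoxynaphthalene-1,4-dione
Product: 17 2-bromo-7-ethoxy-3-ethyl-5,8-dimethoxynaphthalene-1,4-dione
Conditions: (COBr)2 (1.5 equiv), DMF (0.2 equiv), CH2Cl2, 0 °C → rt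
Reagents that add atoms: oxalyl bromide, BrC(=O)C(=O)Br
Why: Vilsmeier-type activation of the vinylogous acid as its O-formiminium ion and addition–elimination of bromide at C2 give the vinylogous acyl bromide, as in the conversion of 2-hydroxy-1,4-naphthoquinones and cyclic 1,3-diones into their halides.

Step 9
Reactants: 16 7-ethoxy-3-ethyl-2-hydroxy-5,8-dimethoxynaphthalene-1,4-dione
Product: 18 (S)-7-ethoxy-3-ethyl-3-hydroxy-5,8-dimethoxynaphthalene-1,2,4(3H)-trione
Conditions: Sc(OTf)3 (10 mol %), C2-symmetric N,N'-dioxide ligand (two pipecolic acid 2,6-diisopropylanilide N-oxide units joined through nitrogen by a 1,3-propanediyl chain, 11 mol %), 2-(phenylsulfonyl)-3-phenyloxaziridine (1.5 equiv), 4 Å MS, CH2Cl2, 0 °C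
Reagents that add atoms: 2-(phenylsulfonyl)-3-phenyloxaziridine, O=S(=O)(c1ccccc1)N1OC1c1ccccc1
Why: Lewis-acid-catalysed asymmetric α-hydroxylation of an enolised β-dicarbonyl by an N-sulfonyloxaziridine (the reaction type also used for hydroxylative dearomatisation of 1-alkyl-2-naphthols), in which the hydroxyquinone binds scandium through O1 and O2, the chiral ligand shields one face of the enolate carbon C3 and oxygen is delivered to the other, so that the quaternary carbinol centre is set as S under catalyst control.

Step 10
Reactants: 17 2-bromo-7-ethoxy-3-ethyl-5,8-dimethoxynaphthalene-1,4-dione; 18 (S)-7-ethoxy-3-ethyl-3-hydroxy-5,8-dimethoxynaphthalene-1,2,4(3H)-trione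
Product: 19 (S)-7-ethoxy-3-[(7-ethoxy-3-ethyl-5,8-dimethoxy-1,4-dioxo-1,4-dihydronaphthalen-2-yl)oxy]-3-ethyl-5,8-dimethoxynaphthalene-1,2,4(3H)-trione
Conditions: 17 (1.3 equiv), Cs2CO3 (1.2 equiv), 4 Å MS, MeCN, −20 → 0 °C, argon
Reagents that add atoms: none
Why: Proposed new method: the caesium alkoxide of the tertiary α-ketol 18 should add to C2 of the vinylogous acyl bromide 17 and the resulting enolate should expel bromide, so that the ether oxygen is the carbinol oxygen, the C3'–O bond is never broken and the S configuration is retained; the closest known reaction type is the alkoxy- and aryloxy-dehalogenation of 2-halo-1,4-naphthoquinones by alcohols or phenols under carbonate base, which has not been shown for a tertiary α-hydroxy-β-diketone as nucleophile.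

Step 11
Reactants: 19 (S)-7-ethoxy-3-[(7-ethoxy-3-ethyl-5,8-dimethoxy-1,4-dioxo-1,4-dihydronaphthalen-2-yl)oxy]-3-ethyl-5,8-dimethoxynaphthalene-1,2,4(3H)-trione
Product: 20 (S)-3-ethyl-3-[(3-ethyl-5,7,8-trihydroxy-1,4-dioxo-1,4-dihydronaphthalen-2-yl)oxy]-5,7,8-trihydroxynaphthalene-1,2,4(3H)-trione (CNP0325426.1)
Conditions: BBr3 (15 equiv), CH2Cl2, −78 °C → rt; then H2O, 0 °C
Reagents that add atoms: none
Why: Lewis-acid ether cleavage by BBr3 (oxonium formation, then bromide attack on methyl or ethyl) should remove the four peri methyl ethers first through carbonyl chelation and the two C7 ethyl ethers at room temperature, while the central ether survives because its alkyl carbon is tertiary and flanked by two carbonyls (no SN2, no ionisation) and the quaternary stereocentre, lacking an α-hydrogen, keeps its S configuration.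

**Compound list**

1 | benzene-1,2,4-triol | Oc1ccc(O)c(O)c1 | starting material
2 | 1,2,4-tris(methoxymethoxy)benzene | COCOc1ccc(OCOC)c(OCOC)c1 | intermediate
3 | iodoethane | CCI | starting material
4 | [2,3,6-tris(methoxymethoxy)phenyl]lithium | [Li]c1c(OCOC)ccc(OCOC)c1OCOC | intermediate
5 | 2-ethyl-1,3,4-tris(methoxymethoxy)benzene | CCc1c(OCOC)ccc(OCOC)c1OCOC | intermediate
6 | 1-bromo-3-ethyl-2,4,5-tris(methoxymethoxy)benzene | CCc1c(OCOC)c(Br)cc(OCOC)c1OCOC | intermediate
7 | hexacarbonylchromium Cr(CO)6 | O=C=[Cr](=C=O)(=C=O)(=C=O)(=C=O)=C=O | starting material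
8 | [3-ethyl-2,4,5-tris(methoxymethoxy)phenyl]lithium | [Li]c1cc(OCOC)c(OCOC)c(CC)c1OCOC | intermediate
9 | lithium pentacarbonyl{[3-ethyl-2,4,5-tris(methoxymethoxy)phenyl](oxido)methylidene}chromate | [Li+].[O-]C(c1cc(OCOC)c(OCOC)c(CC)c1OCOC)=[Cr](=C=O)(=C=O)(=C=O)(=C=O)=C=O | intermediate
10 | pentacarbonyl{[3-ethyl-2,4,5-tris(methoxymethoxy)phenyl](methoxy)methylidene}chromium | CCc1c(OCOC)c(cc(OCOC)c1OCOC)C(OC)=[Cr](=C=O)(=C=O)(=C=O)(=C=O)=C=O | intermediate
11 | ethoxyacetylene | CCOC#C | starting material
12 | tricarbonyl[η6-7-ethoxy-3-ethyl-5-methoxy-1,2,4-tris(methoxymethoxy)naphthalen-8-ol]chromium (metal on the ring C4a–C8a) | CCc1c(OCOC)c2c(OC)cc(OCC)c(O)c2c(OCOC)c1OCOC.O=C=[Cr](=C=O)=C=O | intermediate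
13 | 7-ethoxy-3-ethyl-5-methoxy-1,2,4-tris(methoxymethoxy)naphthalen-8-ol | CCc1c(OCOC)c2c(OC)cc(OCC)c(O)c2c(OCOC)c1OCOC | intermediate
14 | 7-ethoxy-3-ethyl-5,8-dimethoxy-1,2,4-tris(methoxymethoxy)naphthalene | CCc1c(OCOC)c2c(OC)cc(OCC)c(OC)c2c(OCOC)c1OCOC | intermediate
15 | 7-ethoxy-3-ethyl-5,8-dimethoxynaphthalene-1,2,4-triol | CCc1c(O)c2c(OC)cc(OCC)c(OC)c2c(O)c1O | intermediate
16 | 7-ethoxy-3-ethyl-2-hydroxy-5,8-dimethoxynaphthalene-1,4-dione | CCC1=C(O)C(=O)c2c(OC)c(OCC)cc(OC)c2C1=O | intermediate
17 | 2-bromo-7-ethoxy-3-ethyl-5,8-dimethoxynaphthalene-1,4-dione | CCC1=C(Br)C(=O)c2c(OC)c(OCC)cc(OC)c2C1=O | intermediate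
18 | (S)-7-ethoxy-3-ethyl-3-hydroxy-5,8-dimethoxynaphthalene-1,2,4(3H)-trione | O[C@]1(CC)C(=O)C(=O)c2c(OC)c(OCC)cc(OC)c2C1=O | intermediate
19 | (S)-7-ethoxy-3-[(7-ethoxy-3-ethyl-5,8-dimethoxy-1,4-dioxo-1,4-dihydronaphthalen-2-yl)oxy]-3-ethyl-5,8-dimethoxynaphthalene-1,2,4(3H)-trione | CCC1=C(O[C@]2(CC)C(=O)C(=O)c3c(OC)c(OCC)cc(OC)c3C2=O)C(=O)c2c(OC)c(OCC)cc(OC)c2C1=O | intermediate
20 | (S)-3-ethyl-3-[(3-ethyl-5,7,8-trihydroxy-1,4-dioxo-1,4-dihydronaphthalen-2-yl)oxy]-5,7,8-trihydroxynaphthalene-1,2,4(3H)-trione | CCC1=C(O[C@]2(CC)C(=O)C(=O)c3c(O)c(O)cc(O)c3C2=O)C(=O)c2c(O)c(O)cc(O)c2C1=O | target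

**Count and risks**

Total step count: 11. Longest linear sequence: 10 steps (steps 1–7, then step 8 or step 9, then steps 10 and 11).

Steps most likely to fail:

1. Step 10 (Proposed new method). The caesium alkoxide of 18 may undergo a 1,2-acyl shift (α-ketol rearrangement with ring contraction) or transfer an electron to the bromoquinone faster than it adds to the hindered C2, so that the ether does not form or the alcohol loses its constitution and optical purity. The fallback sets out from hydroxyquinone 16 and comes back at 19. Oxidative dehydrodimerisation of 16 with PbO2 in AcOH at rt is the established carbon–oxygen coupling of 2-hydroxy-3-alkyl-1,4-naphthoquinones: one molecule is oxidised to the radical of the trione and is captured at C3 by the enolic oxygen of a second. It should give the racemic ether dimer F1. Preparative HPLC on an amylose tris(3,5-dimethylphenylcarbamate) phase would then separate the enantiomers, the S enantiomer being 19 (assignment by electronic circular dichroism against calculation). This path also makes steps 8 and 9 unnecessary.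

2. Step 9. Oxygen transfer to the weakly nucleophilic, chelated enolate may be slow. Facial discrimination may be poor because C3 lies outside the five-membered chelate ring. The Lewis acid may also induce a ketol shift in the product. The fallback sets out from 16 and comes back at 18. Neutral oxidation of the enol with dimethyldioxirane in acetone at 0 °C (epoxidation of the enol double bond and opening to the α-hydroxy trione) should give the racemic tertiary alcohol F2. This is resolved by preparative supercritical-fluid chromatography on a cellulose tris(3,5-dimethylphenylcarbamate) phase to give 18.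

3. Step 5. With the electron-rich ynol ether the sequence may stop after alkyne insertion at a stabilised alkenyl(ethoxy)carbene complex. The dienylketene may also leave the benzannulation path by four-electron ring closure to a cyclobutenone or by uptake of a second alkyne, and the volatile alkyne may be lost before it reacts. The fallback sets out from 10 and comes back at 14; it closes the same ring and forms the same three bonds. Benzannulation of 10 with 2-ethynyl-4,4,5,5-tetramethyl-1,3,2-dioxaborolane (THF, 50 °C), a reaction type established for alkynylboronates in which boron ends next to the phenol, should give the naphthol boronate F3. O-Methylation (MeI, Cs2CO3, DMF) gives the methyl ether boronate F4. Oxidation of the carbon–boron bond (NaBO3·4H2O, THF/H2O, rt) gives the C7 phenol F5, and O-ethylation (iodoethane, Cs2CO3, DMF) gives 14.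

Further compounds
F1 | step 10 | racemic 7-ethoxy-3-[(7-ethoxy-3-ethyl-5,8-dimethoxy-1,4-dioxo-1,4-dihydronaphthalen-2-yl)oxy]-3-ethyl-5,8-dimethoxynaphthalene-1,2,4(3H)-trione | CCC1=C(OC2(CC)C(=O)C(=O)c3c(OC)c(OCC)cc(OC)c3C2=O)C(=O)c2c(OC)c(OCC)cc(OC)c2C1=O
F2 | step 9 | racemic 7-ethoxy-3-ethyl-3-hydroxy-5,8-dimethoxynaphthalene-1,2,4(3H)-trione | CCC1(O)C(=O)C(=O)c2c(OC)c(OCC)cc(OC)c2C1=O
F3 | step 5 | 3-ethyl-5-methoxy-1,2,4-tris(methoxymethoxy)-7-(4,4,5,5-tetramethyl-1,3,2-dioxaborolan-2-yl)naphthalen-8-ol | CCc1c(OCOC)c2c(OC)cc(B3OC(C)(C)C(C)(C)O3)c(O)c2c(OCOC)c1OCOC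
F4 | step 5 | 2-[3-ethyl-5,8-dimethoxy-1,2,4-tris(methoxymethoxy)naphthalen-7-yl]-4,4,5,5-tetramethyl-1,3,2-dioxaborolane | CCc1c(OCOC)c2c(OC)cc(B3OC(C)(C)C(C)(C)O3)c(OC)c2c(OCOC)c1OCOC
F5 | step 5 | 3-ethyl-5,8-dimethoxy-1,2,4-tris(methoxymethoxy)naphthalen-7-ol | CCc1c(OCOC)c2c(OC)cc(O)c(OC)c2c(OCOC)c1OCOC
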